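A direct plan would arylate the oxygen of 2,3,4-tribromo-6-methoxyphenol A1 with 2-fluorobenzaldehyde A2 by SNAr to give aldehyde A3, exchange the formyl group of A3 for hydroxyl by Baeyer–Villiger oxidation and formate cleavage, and dibrominate the new phenol ring. Its weakest steps would be:
- the SNAr coupling, because a weakly nucleophilic phenoxide flanked by Br and OMe would have to attack a singly activated fluoroarene at high temperature;
- the formyl-to-hydroxyl exchange, because it would spend two operations and a carbon atom that the target does not contain, and hydride migration to the benzoic acid would compete with aryl migration.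

The route rests on taking ring B back to a cyclohexanone, not on cutting the diaryl ether at an arene carbon. The ether oxygen is attached by SN2 to the α-carbon of 2-chlorocyclohexanone, and ring B becomes aromatic only afterwards. The key step exploits the pattern of ring B, in which the hydroxyl carbon C6' lies next to the ether carbon C1' and carries bromine ortho (C5') and para (C3'): bromine turns the ketone C=O into this phenol, dehydrogenates the ring and places both bromines in one operation. The hindered phenoxide thus meets an α-halo ketone instead of a fluoroarene, and no formyl group has to be brought in and degraded.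

Key step: step 3

Assumption: ketone 6 and bromo ketone 7 would be racemic; their single stereocentre disappears on aromatisation, and the target has no stereocentre. Ring A is numbered C1 (ether oxygen), C2–C4 (Br), C5 (H), C6 (OMe); ring B is numbered C1' (ether oxygen), C3' and C5' (Br), C6' (OH).

Step 1
Reactants: 1 guaiacol (2-methoxyphenol)
Product: 4 2,3,4-tribromo-6-methoxyphenol, via 4-bromoguaiacol 2 (not isolated), via 4,6-dibromoguaiacol 3 (not isolated)
Conditions: Br2 (3.0 equiv, dropwise), AcOH, 15 °C to rt
Reagents that add atoms: bromine, BrBr
Why: Threefold electrophilic aromatic bromination of a phenol, in which the free hydroxyl group should direct the first two bromines to its para and ortho carbons and the methoxy group the third to its own para carbon, so that only the C–H ortho to OMe and meta to OH is left and three equivalents without a Lewis acid should not go further.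

Step 2
Reactants: 4 2,3,4-tribromo-6-methoxyphenol; 5 2-chlorocyclohexan-1-one (racemic)
Product: 6 2-(2,3,4-tribromo-6-methoxyphenoxy)cyclohexan-1-one (racemic)
Conditions: K2CO3 (1.5 equiv), DMF, 60 °C
Reagents that add atoms: none
Why: Williamson-type SN2 alkylation of a phenoxide by an α-halo ketone, in which the carbonyl group lowers the barrier at the secondary carbon, the blocked ortho and para positions of the phenoxide leave only O-alkylation, carbonate is too weak a base for a Favorskii rearrangement, and the new stereocentre at C2 is formed as a racemate that step 3 removes.

Step 3
Reactants: 6 2-(2,3,4-tribromo-6-methoxyphenoxy)cyclohexan-1-one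
Product: 9 2,4-dibromo-6-(2,3,4-tribromo-6-methoxyphenoxy)phenol, via tribromo ketone 7 (not isolated), via ortho-bromophenol 8 (not isolated)
Conditions: Br2 (3.0 equiv, dropwise), AcOH, 15 °C to rt; then 70 °C, N2 stream; then Br2 (1.0 equiv), rt
Reagents that add atoms: bromine, BrBr
Why: Halogenative aromatisation of a cyclohexanone, in which acid-catalysed enolisation and bromination should first replace the three α-hydrogens (C2–H and both C6–H) to give 7, warming should then expel HBr across C2–C3 and, through the dienol, across C5–C6 so that enolisation delivers bromophenol 8, and the last equivalent of bromine should enter the free para position by ordinary electrophilic aromatic substitution. The closest known reaction type is the passage from cyclohexanone through a 2,2,6,6-tetrahalocyclohexanone to a 2,6-dihalophenol, together with the bromination–dehydrobromination of cyclohexenones to phenols. No ring is closed, since the carbocycle of ring B comes from 5 and only becomes an arene here: the ketone oxygen ends as the hydroxyl group on C6', the ether carbon C2 as C1', the other α-carbon as C5'–Br and the carbon para to the carbonyl carbon as C3'–Br. No stereocentre is formed, and the one in 6 and 7 is lost. The step needs bromine to end only ortho and para to the new hydroxyl group and ring A to stay untouched, which is secured because only the α-carbons can react before aromatisation, only the para carbon is activated and free after it, and ring A carries three deactivating bromines around a single flanked C–H. The aryl–O–C2 bond should hold because the aryloxy group is a poor leaving group in acetic acid and because acid-induced cyclodehydration onto ring A is excluded by its two substituted ortho positions.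

Compound list
1 | guaiacol (2-methoxyphenol) | COc1ccccc1O | starting material
2 | 4-bromo-2-methoxyphenol (4-bromoguaiacol) | COc1cc(Br)ccc1O | intermediate
3 | 2,4-dibromo-6-methoxyphenol (4,6-dibromoguaiacol) | COc1cc(Br)cc(Br)c1O | intermediate
4 | 2,3,4-tribromo-6-methoxyphenol | COc1cc(Br)c(Br)c(Br)c1O | intermediate
5 | 2-chlorocyclohexan-1-one (racemic) | O=C1CCCCC1Cl | starting material
6 | 2-(2,3,4-tribromo-6-methoxyphenoxy)cyclohexan-1-one (racemic) | COc1cc(Br)c(Br)c(Br)c1OC1CCCCC1=O | intermediate
7 | 2,6,6-tribromo-2-(2,3,4-tribromo-6-methoxyphenoxy)cyclohexan-1-one (racemic) | COc1cc(Br)c(Br)c(Br)c1OC1(Br)CCCC(Br)(Br)C1=O | intermediate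
8 | 2-bromo-6-(2,3,4-tribromo-6-methoxyphenoxy)phenol | COc1cc(Br)c(Br)c(Br)c1Oc1cccc(Br)c1O | intermediate
9 | 2,4-dibromo-6-(2,3,4-tribromo-6-methoxyphenoxy)phenol | COc1cc(Br)c(Br)c(Br)c1Oc1cc(Br)cc(Br)c1O | target

Total step count: 3. Longest linear sequence: 3 steps (1 to 4 to 6 to 9).

Steps most likely to fail

Step 3 (key step). Bromine may be misdirected before the ring is aromatic: addition to the enol ether double bond of a partly dehydrobrominated intermediate would leave bromine meta to the hydroxyl group. Hydrogen bromide may also cleave the C2–O bond of the α-aryloxy ketone before aromatisation is complete. The fallback sets out from phenol 4 and comes back to the route at target 9; it brings the first unsaturation in with the building block and separates aromatisation from bromination. The phenoxide of 4 (K2CO3, DMF, 80 °C) would open racemic 2,3-epoxycyclohexanone F1 at its α-carbon and lose water to give 2-(2,3,4-tribromo-6-methoxyphenoxy)cyclohex-2-en-1-one F2. Catalytic I2 in DMSO at 100 °C, with DMSO as the terminal oxidant, would dehydrogenate F2 to 2-(2,3,4-tribromo-6-methoxyphenoxy)phenol F3 with no bromine in the flask. Br2 (2.0 equiv) in AcOH at rt would then substitute the para position and the free ortho position of the hydroxyl group to give 9.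

Step 2. Substitution at the secondary carbon may be too slow for a phenoxide that is both hindered and weakly basic, so that dehydrochlorination and self-condensation of the chloro ketone would take over. The fallback sets out from phenol 4 and comes back at ketone 6; it uses an electrophile that cannot enolise. The phenoxide of 4 (K2CO3, DMF, 120 °C) would open cyclohexene oxide F4 by anti attack to give racemic trans-2-(2,3,4-tribromo-6-methoxyphenoxy)cyclohexan-1-ol F5. Dess–Martin periodinane (CH2Cl2, rt) would oxidise F5 to 6.

Step 1. The third bromine may enter ortho instead of para to the methoxy group, or bromination may run on to the tetrabromide, which would leave isomeric and over-brominated phenols to separate. The fallback sets out from guaiacol 1 and comes back at phenol 4; it places the third bromine on a ring whose two free positions are equivalent. O-Methylation of 1 (MeI, K2CO3, acetone) would give veratrole F6. Br2 (2.0 equiv) in AcOH would give 4,5-dibromoveratrole F7. A third bromination (Br2, FeBr3 cat., CH2Cl2) could then only give 3,4,5-tribromoveratrole F8. BCl3 (1.0 equiv, CH2Cl2, −78 to 0 °C) should cleave selectively the methoxy group at C2 of F8, which is flanked by OMe and Br and twisted out of the ring plane, to give 4.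

Further compounds
F1 | step 3 | 2,3-epoxycyclohexanone (7-oxabicyclo[4.1.0]heptan-2-one, racemic) | O=C1CCCC2OC12
F2 | step 3 | 2-(2,3,4-tribromo-6-methoxyphenoxy)cyclohex-2-en-1-one | COc1cc(Br)c(Br)c(Br)c1OC1=CCCCC1=O
F3 | step 3 | 2-(2,3,4-tribromo-6-methoxyphenoxy)phenol | COc1cc(Br)c(Br)c(Br)c1Oc1ccccc1O
F4 | step 2 | cyclohexene oxide (7-oxabicyclo[4.1.0]heptane) | C1CCC2OC2C1
F5 | step 2 | trans-2-(2,3,4-tribromo-6-methoxyphenoxy)cyclohexan-1-ol (racemic, one enantiomer drawn) | O[C@@H]1CCCC[C@H]1Oc1c(OC)cc(Br)c(Br)c1Br
F6 | step 1 | veratrole (1,2-dimethoxybenzene) | COc1ccccc1OC
F7 | step 1 | 4,5-dibromoveratrole (1,2-dibromo-4,5-dimethoxybenzene) | COc1cc(Br)c(Br)cc1OC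
F8 | step 1 | 3,4,5-tribromoveratrole (1,2,3-tribromo-4,5-dimethoxybenzene) | COc1cc(Br)c(Br)c(Br)c1OC
A1 | direct plan | 2,3,4-tribromo-6-methoxyphenol | COc1cc(Br)c(Br)c(Br)c1O
A2 | direct plan | 2-fluorobenzaldehyde | O=Cc1ccccc1F
A3 | direct plan | 2-(2,3,4-tribromo-6-methoxyphenoxy)benzaldehyde | COc1cc(Br)c(Br)c(Br)c1Oc1ccccc1C=O
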